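**Retrosynthetic overview**

1. The last ring made is dihydrobenzofuran ring B (on C4 of the oxolane). Its C2–C3 bond is formed by rhodium-carbene 1,5-C–H insertion of a diaryldiazomethane into the ortho O–CH2–aryl ether; fluoride-triggered cis → trans epimerisation at C2 and global hydrogenolysis follow.
2. The carbene precursor is a hydrazone made from an aryl nitrile and an aryl Grignard reagent. The oxolane comes from an all-trans 3,4,5-triaryl-γ-butyrolactone by aryl addition and hydride reduction of the oxocarbenium ion (2,3-cis).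
3. The lactone comes from anti-selective cinnamylboration of 4-(benzyloxy)benzaldehyde (C4, C5), then palladium-catalysed α-arylation with the ring A bromide (C3). Ring A is made earlier by the same C–H insertion; both arenes derive from aldehyde 3.
4. Order of ring formation: dihydrobenzofuran ring A → butyrolactone (the oxolane ring at the lactone oxidation level) → dihydrobenzofuran ring B.
5. Enabling feature: in the benzene ring of ring B, C3a carries the carbene carbon (future C3) ortho to C7a–O1–CH2–Ar. The carbene carbon, C3a, C7a, O1 and the benzylic CH2 form the five-atom array for 1,5-insertion, and that C–H bond is hydridic (α to O1 and to a 4-silyloxyphenyl ring).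

Key step: step 20

**Remarks before the steps**

- Assumption: the sense of induction of (R)-TRIP ((R)-3,3′-bis(2,4,6-triisopropylphenyl)-1,1′-binaphthyl-2,2′-diyl hydrogen phosphate) is taken to be the one drawn; if a model substrate shows the opposite sense, the antipodal catalyst is used. The enantiomer of Rh2(PTAD)4 (dirhodium tetrakis[(1-adamantyl)(phthalimido)acetate]) that delivers the drawn products is identified on a model substrate.
- Name shorthand: RA = (2S,3S)-6-(benzyloxy)-2-[4-(benzyloxy)phenyl]-3-[3,5-bis(benzyloxy)phenyl]-2,3-dihydro-1-benzofuran-4-yl (ring A unit). CA = 5-(benzyloxy)-2-cyano-3-({4-[(triisopropylsilyl)oxy]benzyl}oxy)phenyl.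
- Oxolane numbering: O1; C2 carries the aryl group cis to the C3 substituent; C3 carries ring A; C4 carries ring B (or its precursor aryl); C5.

**Route**

Step 1
Reactants: 1 5-bromobenzene-1,3-diol
Product: 2 2-bromo-4,6-dihydroxybenzaldehyde
Conditions: POCl3, DMF, MeCN, 0 °C → rt; then H2O, 50 °C
Reagents that add atoms: N,N-dimethylformamide (CN(C)C=O); water (O)
Why: Vilsmeier–Haack formylation should occur at the resorcinol position ortho/para to the two hydroxyl groups and next to bromine, as with resorcinol and orcinol; no stereocentre.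

Step 2
Reactants: 2 2-bromo-4,6-dihydroxybenzaldehyde
Product: 3 4-(benzyloxy)-2-bromo-6-hydroxybenzaldehyde
Conditions: BnBr (1.05 equiv), NaHCO3, KI (cat.), MeCN, 80 °C
Reagents that add atoms: benzyl bromide (BrCc1ccccc1)
Why: Williamson etherification with a weak base should alkylate only the para hydroxyl, because the ortho hydroxyl is held in a hydrogen bond to the formyl group.

Step 3
Reactants: 3 4-(benzyloxy)-2-bromo-6-hydroxybenzaldehyde; 4 1-(benzyloxy)-4-(chloromethyl)benzene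
Product: 5 4-(benzyloxy)-2-{[4-(benzyloxy)benzyl]oxy}-6-bromobenzaldehyde
Conditions: K2CO3, KI (cat.), DMF, 60 °C
Reagents that add atoms: none
Why: Williamson etherification of the chelated phenol under more forcing conditions installs the O–CH2–aryl group that later becomes C2 of ring A with its aryl substituent.

Step 4
Reactants: 5 4-(benzyloxy)-2-{[4-(benzyloxy)benzyl]oxy}-6-bromobenzaldehyde
Product: 7 4-(benzyloxy)-2-{[4-(benzyloxy)benzyl]oxy}-6-bromobenzonitrile, via aldoxime 6 (not isolated)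
Conditions: NH2OH·HCl, NaOAc, EtOH, 60 °C; then Ac2O, Et3N, THF, 60 °C
Reagents that add atoms: hydroxylamine hydrochloride (NO.Cl)
Why: Oxime formation followed by acetylation and base-induced elimination of acetic acid is a standard aldehyde-to-nitrile conversion.

Step 5
Reactants: 8 1,3-bis(benzyloxy)-5-bromobenzene
Product: 9 [3,5-bis(benzyloxy)phenyl]magnesium bromide (stock solution in THF, titrated and kept under argon)
Conditions: Mg turnings, LiCl, I2 (cat.), THF, rt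
Reagents that add atoms: magnesium ([Mg])
Why: Grignard reagent formation by insertion of magnesium into the aryl C–Br bond, eased by LiCl; the benzyl ethers are inert, no stereocentre is involved, and the one titrated solution serves steps 6 and 19.

Step 6
Reactants: 7 4-(benzyloxy)-2-{[4-(benzyloxy)benzyl]oxy}-6-bromobenzonitrile; 9 [3,5-bis(benzyloxy)phenyl]magnesium bromide
Product: 11 [4-(benzyloxy)-2-{[4-(benzyloxy)benzyl]oxy}-6-bromophenyl][3,5-bis(benzyloxy)phenyl]methanone hydrazone, via N-H ketimine 10 (not isolated)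
Conditions: 9 (1.5 equiv), CuBr·SMe2 (5 mol %), THF, 65 °C; MeOH, 0 °C; then N2H4·H2O, AcOH (cat.), EtOH, 60 °C
Reagents that add atoms: hydrazine (NN)
Why: Copper-catalysed Grignard addition to the nitrile gives the N-H ketimine and transimination with hydrazine gives the hydrazone, which avoids condensing hydrazine with a doubly ortho-substituted ketone and avoids heating an ortho-bromoaryl ketone with hydrazine; bromine–magnesium exchange between an aryl Grignard reagent and an aryl bromide should be slow by comparison.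

Step 7
Reactants: 11 [4-(benzyloxy)-2-{[4-(benzyloxy)benzyl]oxy}-6-bromophenyl][3,5-bis(benzyloxy)phenyl]methanone hydrazone
Product: 14 (2S,3S)-6-(benzyloxy)-2-[4-(benzyloxy)phenyl]-3-[3,5-bis(benzyloxy)phenyl]-4-bromo-2,3-dihydro-1-benzofuran, via diazo compound 12 (not isolated), via cis-dihydrobenzofuran 13 (not isolated)
Conditions: MnO2, CH2Cl2, 0 °C → rt; filtration; Rh2(PTAD)4 (1 mol %) of the enantiomeric series that gives (2R,3S)-13, CH2Cl2, −20 → 0 °C; then CF3CO2H, CH2Cl2, 0 °C → rt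
Reagents that add atoms: none
Why: Enantioselective intramolecular C–H insertion of the donor/donor rhodium carbene into the ortho benzylic ether should give the cis-(2R,3S) ring with C3 set by the catalyst, and acid then inverts C2 by reversible heterolysis of the C2–O bond (4-alkoxybenzylic cation) to the more stable trans-(2S,3S) isomer.

Step 8
Reactants: 15 4-hydroxybenzaldehyde
Product: 16 4-[(triisopropylsilyl)oxy]benzaldehyde
Conditions: i-Pr3SiCl, imidazole, DMF, rt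
Reagents that add atoms: chlorotriisopropylsilane (CC(C)[Si](Cl)(C(C)C)C(C)C)
Why: Standard phenol silylation; the triisopropylsilyl ether is chosen because it must survive mild bases and hydrazine until step 21.

Step 9
Reactants: 16 4-[(triisopropylsilyl)oxy]benzaldehyde
Product: 17 {4-[(triisopropylsilyl)oxy]phenyl}methanol
Conditions: NaBH4, MeOH, 0 °C
Reagents that add atoms: none
Why: Borohydride reduction of an aromatic aldehyde.

Step 10
Reactants: 3 4-(benzyloxy)-2-bromo-6-hydroxybenzaldehyde; 17 {4-[(triisopropylsilyl)oxy]phenyl}methanol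
Product: 18 4-(benzyloxy)-2-bromo-6-({4-[(triisopropylsilyl)oxy]benzyl}oxy)benzaldehyde
Conditions: PPh3, DIAD, THF, 0 °C → rt
Reagents that add atoms: none
Why: Mitsunobu etherification of the acidic salicylaldehyde-type phenol with a benzylic alcohol under neutral conditions, which spares the aryl silyl ether.

Step 11
Reactants: 18 4-(benzyloxy)-2-bromo-6-({4-[(triisopropylsilyl)oxy]benzyl}oxy)benzaldehyde
Product: 20 4-(benzyloxy)-2-bromo-6-({4-[(triisopropylsilyl)oxy]benzyl}oxy)benzonitrile, via aldoxime 19 (not isolated)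
Conditions: NH2OH·HCl, NaOAc, EtOH, 60 °C; then Ac2O, Et3N, THF, 60 °C
Reagents that add atoms: hydroxylamine hydrochloride (NO.Cl)
Why: Same aldoxime dehydration as in step 4; the nitrile stores the future C3 of ring B in a form inert to the steps up to 18.

Step 12
Reactants: 20 4-(benzyloxy)-2-bromo-6-({4-[(triisopropylsilyl)oxy]benzyl}oxy)benzonitrile
Product: 21 4-(benzyloxy)-2-ethenyl-6-({4-[(triisopropylsilyl)oxy]benzyl}oxy)benzonitrile
Conditions: Bu3SnCH=CH2, Pd(PPh3)4 (5 mol %), toluene, 100 °C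
Reagents that add atoms: tributyl(vinyl)stannane (C=C[Sn](CCCC)(CCCC)CCCC)
Why: Stille vinylation of an aryl bromide activated by the ortho nitrile, under neutral conditions that spare the silyl ether.

Step 13
Reactants: 21 4-(benzyloxy)-2-ethenyl-6-({4-[(triisopropylsilyl)oxy]benzyl}oxy)benzonitrile
Product: 22 4-(benzyloxy)-2-[(1E)-3-(4,4,5,5-tetramethyl-1,3,2-dioxaborolan-2-yl)prop-1-en-1-yl]-6-({4-[(triisopropylsilyl)oxy]benzyl}oxy)benzonitrile
Conditions: allylB(pin) (3 equiv), second-generation Grubbs catalyst RuCl2(H2IMes)(PCy3)(=CHPh) (5 mol %), CH2Cl2, 40 °C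
Reagents that add atoms: allylboronic acid pinacol ester (C=CCB1OC(C)(C)C(C)(C)O1)
Why: Olefin cross-metathesis of a styrene with the allylboronate should give the E-configured γ-aryl allylboronate (thermodynamic E selectivity of styrenyl products).

Step 14
Reactants: 22 4-(benzyloxy)-2-[(1E)-3-(4,4,5,5-tetramethyl-1,3,2-dioxaborolan-2-yl)prop-1-en-1-yl]-6-({4-[(triisopropylsilyl)oxy]benzyl}oxy)benzonitrile; 23 4-(benzyloxy)benzaldehyde
Product: 24 (1R,2S)-1-[4-(benzyloxy)phenyl]-2-(CA)but-3-en-1-ol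
Conditions: (R)-TRIP (5 mol %), 4 Å molecular sieves, toluene, −30 °C; aqueous work-up
Reagents that add atoms: none
Why: Chiral phosphoric acid-catalysed allylboration through a closed chair (Zimmerman–Traxler) transition state; the E-boronate gives the anti product and the acid selects the aldehyde face, which sets C1 (R) and C2 (S), the future oxolane C5 and C4.

Step 15
Reactants: 24 (1R,2S)-1-[4-(benzyloxy)phenyl]-2-(CA)but-3-en-1-ol
Product: 25 (3S,4R)-4-[4-(benzyloxy)phenyl]-3-(CA)butane-1,4-diol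
Conditions: 9-BBN (2.5 equiv), THF, 0 °C → rt; then NaBO3·4H2O, THF–H2O, rt
Reagents that add atoms: sodium perborate ([Na+].O[B-](O)(O)OO)
Why: Anti-Markovnikov hydroboration of the terminal alkene and mild perborate oxidation; nitrile and silyl ether are inert and no stereocentre is touched.

Step 16
Reactants: 25 (3S,4R)-4-[4-(benzyloxy)phenyl]-3-(CA)butane-1,4-diol
Product: 27 (4S,5R)-5-[4-(benzyloxy)phenyl]-4-(CA)oxolan-2-one, via lactol 26 (not isolated)
Conditions: TEMPO (20 mol %), PhI(OAc)2 (2.5 equiv), CH2Cl2, rt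
Reagents that add atoms: none
Why: Oxoammonium oxidation selective for the primary alcohol gives the hydroxy aldehyde, which closes to the lactol and is oxidised on to the trans-4,5-diaryl lactone; this closes the oxolane ring at the lactone oxidation level.

Step 17
Reactants: 27 (4S,5R)-5-[4-(benzyloxy)phenyl]-4-(CA)oxolan-2-one; 14 (2S,3S)-6-(benzyloxy)-2-[4-(benzyloxy)phenyl]-3-[3,5-bis(benzyloxy)phenyl]-4-bromo-2,3-dihydro-1-benzofuran
Product: 29 (3S,4S,5R)-5-[4-(benzyloxy)phenyl]-4-(CA)-3-(RA)oxolan-2-one, via silyl ketene acetal 28 (not isolated)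
Conditions: LiN(SiMe3)2, Me3SiCl (internal quench), THF, −78 °C; then 14, Pd(dba)2 (5 mol %), P(t-Bu)3 (10 mol %), ZnF2 (0.6 equiv), DMF, 80 °C; DBU (0.2 equiv), CH2Cl2, rt
Reagents that add atoms: none
Why: Palladium-catalysed α-arylation of the trimethylsilyl ketene acetal keeps the concentration of free enolate next to the ortho-cyanoaryl group low (against Thorpe-type cyclisation); the aryl group is delivered anti to the C4 aryl and the epimerisable C3 centre should end trans (all-trans lactone, thermodynamic).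

Step 18
Reactants: 29 (3S,4S,5R)-5-[4-(benzyloxy)phenyl]-4-(CA)-3-(RA)oxolan-2-one; 30 [4-(benzyloxy)phenyl]magnesium bromide
Product: 32 (2S,3S,4S,5R)-2,5-bis[4-(benzyloxy)phenyl]-4-(CA)-3-(RA)oxolane, via hemiketal 31 (not isolated)
Conditions: 30, CeCl3, THF, −78 °C; aq NH4Cl; then Et3SiH, BF3·OEt2, CH2Cl2, −78 °C
Reagents that add atoms: none
Why: The cerium-modified Grignard reagent should add once to the lactone without enolising C3 or touching the hindered nitrile; the 2-aryl oxocarbenium ion then takes hydride on the face anti to the C3 substituent, placing the C2 aryl cis to ring A (the 2,3-cis outcome of hemiketal reductions in 2,5-diaryl tetrahydrofuran lignan synthesis).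

Step 19
Reactants: 32 (2S,3S,4S,5R)-2,5-bis[4-(benzyloxy)phenyl]-4-(CA)-3-(RA)oxolane; 9 [3,5-bis(benzyloxy)phenyl]magnesium bromide
Product: 34 (2S,3S,4S,5R)-2,5-bis[4-(benzyloxy)phenyl]-4-{5-(benzyloxy)-2-[[3,5-bis(benzyloxy)phenyl](hydrazinylidene)methyl]-3-({4-[(triisopropylsilyl)oxy]benzyl}oxy)phenyl}-3-(RA)oxolane, via N-H ketimine 33 (not isolated)
Conditions: 9 (3 equiv), CuBr·SMe2 (5 mol %), THF–toluene, 70 °C; MeOH; then N2H4·H2O, AcOH (cat.), EtOH–THF, 50 °C
Reagents that add atoms: hydrazine (NN)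
Why: As in step 6, copper-catalysed Grignard addition to the nitrile and transimination give the N-unsubstituted hydrazone of a ketone too hindered for direct condensation; the oxolane, ring A and the silyl ether tolerate these conditions.

Step 20
Reactants: 34 (2S,3S,4S,5R)-2,5-bis[4-(benzyloxy)phenyl]-4-{5-(benzyloxy)-2-[[3,5-bis(benzyloxy)phenyl](hydrazinylidene)methyl]-3-({4-[(triisopropylsilyl)oxy]benzyl}oxy)phenyl}-3-(RA)oxolane
Product: 36 (2S,3S,4S,5R)-2,5-bis[4-(benzyloxy)phenyl]-4-[(2R,3S)-6-(benzyloxy)-3-[3,5-bis(benzyloxy)phenyl]-2-{4-[(triisopropylsilyl)oxy]phenyl}-2,3-dihydro-1-benzofuran-4-yl]-3-(RA)oxolane, via diazo compound 35 (not isolated)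
Conditions: MnO2, CH2Cl2, 0 °C → rt; filtration; Rh2(PTAD)4 (2 mol %) as the enantiomer that leads to the (2R,3S) ring B, CH2Cl2, −20 → 0 °C
Reagents that add atoms: none
Why: MnO2 oxidises the hydrazone to the diaryldiazomethane, which the dirhodium carboxylate turns into a donor/donor carbene; the carbene carbon takes hydride from the ortho O–CH2–aryl group and the oxocarbenium/rhodium-bound carbanion pair collapses to the C2–C3 bond (stepwise 1,5-C–H insertion). The closest known reaction type is the enantioselective intramolecular C–H insertion of donor/donor carbenes from 2-(benzyloxy)benzophenone hydrazones, which gives cis-2,3-diaryl-2,3-dihydrobenzofurans. The one ring formed, the dihydrofuran ring B, closes by C2–C3 bond formation through the five-atom array carbene C–C3a–C7a–O1–CH2. C3 (S) is set by the chiral carboxylate ligands, which select the carbene face, and C2 (R) follows from the cis-selective collapse; its inversion is planned for step 21. The step needs site selectivity over the tertiary oxolane C3–H and C5–H bonds (also in 1,5-relation through C4) and over ylide formation at the oxolane oxygen. The ether CH2 is secondary, freely rotating and the most hydridic C–H (α to oxygen and to the 4-silyloxyphenyl ring), the oxolane C–H bonds are shielded by their aryl groups and turned out of the arene plane, and donor/donor carbenes are weak enough electrophiles to favour C–H insertion over oxonium ylides.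

Step 21
Reactants: 36 (2S,3S,4S,5R)-2,5-bis[4-(benzyloxy)phenyl]-4-[(2R,3S)-6-(benzyloxy)-3-[3,5-bis(benzyloxy)phenyl]-2-{4-[(triisopropylsilyl)oxy]phenyl}-2,3-dihydro-1-benzofuran-4-yl]-3-(RA)oxolane
Product: 38 (2S,3S,4S,5R)-2,5-bis[4-(benzyloxy)phenyl]-4-[(2S,3S)-6-(benzyloxy)-3-[3,5-bis(benzyloxy)phenyl]-2-(4-hydroxyphenyl)-2,3-dihydro-1-benzofuran-4-yl]-3-(RA)oxolane, via cis phenol 37 (not isolated)
Conditions: Bu4NF (1.5 equiv), THF, 0 → 40 °C; aq NH4Cl
Reagents that add atoms: none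
Why: Fluoride frees the only phenoxide in the molecule, which opens ring B reversibly to a para-quinone methide and an aryloxide (retro-oxa-Michael) and recloses to the more stable trans isomer (C2 R → S, C3 untouched), as in the base-induced C2 epimerisation of 2-(4-hydroxyphenyl) benzo-fused cyclic ethers; the acid-labile 2,3-cis oxolane and ring A carry no free para-hydroxyl and should stay intact.

Step 22
Reactants: 38 (2S,3S,4S,5R)-2,5-bis[4-(benzyloxy)phenyl]-4-[(2S,3S)-6-(benzyloxy)-3-[3,5-bis(benzyloxy)phenyl]-2-(4-hydroxyphenyl)-2,3-dihydro-1-benzofuran-4-yl]-3-(RA)oxolane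
Product: 39 (2S,3S,4S,5R)-2,5-bis(4-hydroxyphenyl)-3,4-bis[(2S,3S)-3-(3,5-dihydroxyphenyl)-6-hydroxy-2-(4-hydroxyphenyl)-2,3-dihydro-1-benzofuran-4-yl]oxolane
Conditions: H2 (1 atm), Pd/C, EtOAc–MeOH, rt
Reagents that add atoms: none
Why: Hydrogenolysis of the nine primary O-benzyl ethers under neutral conditions; the hindered secondary benzylic C–O bonds of the oxolane and the dihydrobenzofurans should survive, as in debenzylations of 2,5-diaryl tetrahydrofuran lignans, and no acid is present to epimerise oxolane C2.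

**Compound list**

1 | 5-bromobenzene-1,3-diol | Oc1cc(O)cc(Br)c1 | starting material
2 | 2-bromo-4,6-dihydroxybenzaldehyde | O=Cc1c(O)cc(O)cc1Br | intermediate
3 | 4-(benzyloxy)-2-bromo-6-hydroxybenzaldehyde | O=Cc1c(O)cc(OCc2ccccc2)cc1Br | intermediate
4 | 1-(benzyloxy)-4-(chloromethyl)benzene | ClCc1ccc(OCc2ccccc2)cc1 | starting material
5 | 4-(benzyloxy)-2-{[4-(benzyloxy)benzyl]oxy}-6-bromobenzaldehyde | O=Cc1c(OCc2ccc(OCc3ccccc3)cc2)cc(OCc2ccccc2)cc1Br | intermediate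
6 | aldoxime of 5 | ON=Cc1c(OCc2ccc(OCc3ccccc3)cc2)cc(OCc2ccccc2)cc1Br | intermediate
7 | 4-(benzyloxy)-2-{[4-(benzyloxy)benzyl]oxy}-6-bromobenzonitrile | N#Cc1c(OCc2ccc(OCc3ccccc3)cc2)cc(OCc2ccccc2)cc1Br | intermediate
8 | 1,3-bis(benzyloxy)-5-bromobenzene | Brc1cc(OCc2ccccc2)cc(OCc2ccccc2)c1 | starting material
9 | [3,5-bis(benzyloxy)phenyl]magnesium bromide (THF stock solution) | Br[Mg]c1cc(OCc2ccccc2)cc(OCc2ccccc2)c1 | intermediate
10 | N-H ketimine from 7 and 9 | N=C(c1cc(OCc2ccccc2)cc(OCc2ccccc2)c1)c1c(OCc2ccc(OCc3ccccc3)cc2)cc(OCc2ccccc2)cc1Br | intermediate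
11 | [4-(benzyloxy)-2-{[4-(benzyloxy)benzyl]oxy}-6-bromophenyl][3,5-bis(benzyloxy)phenyl]methanone hydrazone | NN=C(c1cc(OCc2ccccc2)cc(OCc2ccccc2)c1)c1c(OCc2ccc(OCc3ccccc3)cc2)cc(OCc2ccccc2)cc1Br | intermediate
12 | diazo compound from 11 | [N-]=[N+]=C(c1cc(OCc2ccccc2)cc(OCc2ccccc2)c1)c1c(OCc2ccc(OCc3ccccc3)cc2)cc(OCc2ccccc2)cc1Br | intermediate
13 | (2R,3S)-6-(benzyloxy)-2-[4-(benzyloxy)phenyl]-3-[3,5-bis(benzyloxy)phenyl]-4-bromo-2,3-dihydro-1-benzofuran (cis) | Brc1cc(OCc2ccccc2)cc2O[C@@H](c3ccc(OCc4ccccc4)cc3)[C@@H](c3cc(OCc4ccccc4)cc(OCc4ccccc4)c3)c12 | intermediate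
14 | (2S,3S)-6-(benzyloxy)-2-[4-(benzyloxy)phenyl]-3-[3,5-bis(benzyloxy)phenyl]-4-bromo-2,3-dihydro-1-benzofuran (trans) | Brc1cc(OCc2ccccc2)cc2O[C@H](c3ccc(OCc4ccccc4)cc3)[C@@H](c3cc(OCc4ccccc4)cc(OCc4ccccc4)c3)c12 | intermediate
15 | 4-hydroxybenzaldehyde | O=Cc1ccc(O)cc1 | starting material
16 | 4-[(triisopropylsilyl)oxy]benzaldehyde | O=Cc1ccc(O[Si](C(C)C)(C(C)C)C(C)C)cc1 | intermediate
17 | {4-[(triisopropylsilyl)oxy]phenyl}methanol | OCc1ccc(O[Si](C(C)C)(C(C)C)C(C)C)cc1 | intermediate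
18 | 4-(benzyloxy)-2-bromo-6-({4-[(triisopropylsilyl)oxy]benzyl}oxy)benzaldehyde | O=Cc1c(OCc2ccc(O[Si](C(C)C)(C(C)C)C(C)C)cc2)cc(OCc2ccccc2)cc1Br | intermediate
19 | aldoxime of 18 | ON=Cc1c(OCc2ccc(O[Si](C(C)C)(C(C)C)C(C)C)cc2)cc(OCc2ccccc2)cc1Br | intermediate
20 | 4-(benzyloxy)-2-bromo-6-({4-[(triisopropylsilyl)oxy]benzyl}oxy)benzonitrile | N#Cc1c(OCc2ccc(O[Si](C(C)C)(C(C)C)C(C)C)cc2)cc(OCc2ccccc2)cc1Br | intermediate
21 | 4-(benzyloxy)-2-ethenyl-6-({4-[(triisopropylsilyl)oxy]benzyl}oxy)benzonitrile | N#Cc1c(OCc2ccc(O[Si](C(C)C)(C(C)C)C(C)C)cc2)cc(OCc2ccccc2)cc1C=C | intermediate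
22 | 4-(benzyloxy)-2-[(1E)-3-(4,4,5,5-tetramethyl-1,3,2-dioxaborolan-2-yl)prop-1-en-1-yl]-6-({4-[(triisopropylsilyl)oxy]benzyl}oxy)benzonitrile | N#Cc1c(OCc2ccc(O[Si](C(C)C)(C(C)C)C(C)C)cc2)cc(OCc2ccccc2)cc1/C=C/CB1OC(C)(C)C(C)(C)O1 | intermediate
23 | 4-(benzyloxy)benzaldehyde | O=Cc1ccc(OCc2ccccc2)cc1 | starting material
24 | (1R,2S)-1-[4-(benzyloxy)phenyl]-2-(CA)but-3-en-1-ol | C=C[C@@H](c1cc(OCc2ccccc2)cc(OCc2ccc(O[Si](C(C)C)(C(C)C)C(C)C)cc2)c1C#N)[C@@H](O)c1ccc(OCc2ccccc2)cc1 | intermediate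
25 | (3S,4R)-4-[4-(benzyloxy)phenyl]-3-(CA)butane-1,4-diol | OCC[C@@H](c1cc(OCc2ccccc2)cc(OCc2ccc(O[Si](C(C)C)(C(C)C)C(C)C)cc2)c1C#N)[C@@H](O)c1ccc(OCc2ccccc2)cc1 | intermediate
26 | (4S,5R)-5-[4-(benzyloxy)phenyl]-4-(CA)oxolan-2-ol (both anomers) | OC1C[C@@H](c2cc(OCc3ccccc3)cc(OCc3ccc(O[Si](C(C)C)(C(C)C)C(C)C)cc3)c2C#N)[C@H](c2ccc(OCc3ccccc3)cc2)O1 | intermediate
27 | (4S,5R)-5-[4-(benzyloxy)phenyl]-4-(CA)oxolan-2-one | O=C1C[C@@H](c2cc(OCc3ccccc3)cc(OCc3ccc(O[Si](C(C)C)(C(C)C)C(C)C)cc3)c2C#N)[C@H](c2ccc(OCc3ccccc3)cc2)O1 | intermediate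
28 | trimethylsilyl ketene acetal of 27 | C[Si](C)(C)OC1=C[C@@H](c2cc(OCc3ccccc3)cc(OCc3ccc(O[Si](C(C)C)(C(C)C)C(C)C)cc3)c2C#N)[C@H](c2ccc(OCc3ccccc3)cc2)O1 | intermediate
29 | (3S,4S,5R)-5-[4-(benzyloxy)phenyl]-4-(CA)-3-(RA)oxolan-2-one | O=C1[C@H](c2cc(OCc3ccccc3)cc3O[C@H](c4ccc(OCc5ccccc5)cc4)[C@@H](c4cc(OCc5ccccc5)cc(OCc5ccccc5)c4)c23)[C@@H](c2cc(OCc3ccccc3)cc(OCc3ccc(O[Si](C(C)C)(C(C)C)C(C)C)cc3)c2C#N)[C@H](c2ccc(OCc3ccccc3)cc2)O1 | intermediate
30 | [4-(benzyloxy)phenyl]magnesium bromide (THF solution) | Br[Mg]c1ccc(OCc2ccccc2)cc1 | starting material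
31 | (3S,4S,5R)-2,5-bis[4-(benzyloxy)phenyl]-4-(CA)-3-(RA)oxolan-2-ol (both anomers, in equilibrium with the hydroxy ketone) | OC1(c2ccc(OCc3ccccc3)cc2)O[C@@H](c2ccc(OCc3ccccc3)cc2)[C@H](c2cc(OCc3ccccc3)cc(OCc3ccc(O[Si](C(C)C)(C(C)C)C(C)C)cc3)c2C#N)[C@H]1c1cc(OCc2ccccc2)cc2O[C@H](c3ccc(OCc4ccccc4)cc3)[C@@H](c3cc(OCc4ccccc4)cc(OCc4ccccc4)c3)c12 | intermediate
32 | (2S,3S,4S,5R)-2,5-bis[4-(benzyloxy)phenyl]-4-(CA)-3-(RA)oxolane | C(c1ccccc1)Oc1ccc(cc1)[C@H]1O[C@@H](c2ccc(OCc3ccccc3)cc2)[C@H](c2cc(OCc3ccccc3)cc(OCc3ccc(O[Si](C(C)C)(C(C)C)C(C)C)cc3)c2C#N)[C@H]1c1cc(OCc2ccccc2)cc2O[C@H](c3ccc(OCc4ccccc4)cc3)[C@@H](c3cc(OCc4ccccc4)cc(OCc4ccccc4)c3)c12 | intermediate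
33 | N-H ketimine from 32 and 9 | C(c1ccccc1)Oc1ccc(cc1)[C@H]1O[C@@H](c2ccc(OCc3ccccc3)cc2)[C@H](c2cc(OCc3ccccc3)cc(OCc3ccc(O[Si](C(C)C)(C(C)C)C(C)C)cc3)c2C(=N)c2cc(OCc3ccccc3)cc(OCc3ccccc3)c2)[C@H]1c1cc(OCc2ccccc2)cc2O[C@H](c3ccc(OCc4ccccc4)cc3)[C@@H](c3cc(OCc4ccccc4)cc(OCc4ccccc4)c3)c12 | intermediate
34 | (2S,3S,4S,5R)-2,5-bis[4-(benzyloxy)phenyl]-4-{5-(benzyloxy)-2-[[3,5-bis(benzyloxy)phenyl](hydrazinylidene)methyl]-3-({4-[(triisopropylsilyl)oxy]benzyl}oxy)phenyl}-3-(RA)oxolane | C(c1ccccc1)Oc1ccc(cc1)[C@H]1O[C@@H](c2ccc(OCc3ccccc3)cc2)[C@H](c2cc(OCc3ccccc3)cc(OCc3ccc(O[Si](C(C)C)(C(C)C)C(C)C)cc3)c2C(=NN)c2cc(OCc3ccccc3)cc(OCc3ccccc3)c2)[C@H]1c1cc(OCc2ccccc2)cc2O[C@H](c3ccc(OCc4ccccc4)cc3)[C@@H](c3cc(OCc4ccccc4)cc(OCc4ccccc4)c3)c12 | intermediate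
35 | diazo compound from 34 | C(c1ccccc1)Oc1ccc(cc1)[C@H]1O[C@@H](c2ccc(OCc3ccccc3)cc2)[C@H](c2cc(OCc3ccccc3)cc(OCc3ccc(O[Si](C(C)C)(C(C)C)C(C)C)cc3)c2C(=[N+]=[N-])c2cc(OCc3ccccc3)cc(OCc3ccccc3)c2)[C@H]1c1cc(OCc2ccccc2)cc2O[C@H](c3ccc(OCc4ccccc4)cc3)[C@@H](c3cc(OCc4ccccc4)cc(OCc4ccccc4)c3)c12 | intermediate
36 | (2S,3S,4S,5R)-2,5-bis[4-(benzyloxy)phenyl]-4-[(2R,3S)-6-(benzyloxy)-3-[3,5-bis(benzyloxy)phenyl]-2-{4-[(triisopropylsilyl)oxy]phenyl}-2,3-dihydro-1-benzofuran-4-yl]-3-(RA)oxolane (ring B cis) | C(c1ccccc1)Oc1ccc(cc1)[C@H]1O[C@@H](c2ccc(OCc3ccccc3)cc2)[C@H](c2cc(OCc3ccccc3)cc3O[C@@H](c4ccc(O[Si](C(C)C)(C(C)C)C(C)C)cc4)[C@@H](c4cc(OCc5ccccc5)cc(OCc5ccccc5)c4)c23)[C@H]1c1cc(OCc2ccccc2)cc2O[C@H](c3ccc(OCc4ccccc4)cc3)[C@@H](c3cc(OCc4ccccc4)cc(OCc4ccccc4)c3)c12 | intermediate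
37 | (2S,3S,4S,5R)-2,5-bis[4-(benzyloxy)phenyl]-4-[(2R,3S)-6-(benzyloxy)-3-[3,5-bis(benzyloxy)phenyl]-2-(4-hydroxyphenyl)-2,3-dihydro-1-benzofuran-4-yl]-3-(RA)oxolane (ring B cis phenol) | C(c1ccccc1)Oc1ccc(cc1)[C@H]1O[C@@H](c2ccc(OCc3ccccc3)cc2)[C@H](c2cc(OCc3ccccc3)cc3O[C@@H](c4ccc(O)cc4)[C@@H](c4cc(OCc5ccccc5)cc(OCc5ccccc5)c4)c23)[C@H]1c1cc(OCc2ccccc2)cc2O[C@H](c3ccc(OCc4ccccc4)cc3)[C@@H](c3cc(OCc4ccccc4)cc(OCc4ccccc4)c3)c12 | intermediate
38 | (2S,3S,4S,5R)-2,5-bis[4-(benzyloxy)phenyl]-4-[(2S,3S)-6-(benzyloxy)-3-[3,5-bis(benzyloxy)phenyl]-2-(4-hydroxyphenyl)-2,3-dihydro-1-benzofuran-4-yl]-3-(RA)oxolane (ring B trans phenol) | C(c1ccccc1)Oc1ccc(cc1)[C@H]1O[C@@H](c2ccc(OCc3ccccc3)cc2)[C@H](c2cc(OCc3ccccc3)cc3O[C@H](c4ccc(O)cc4)[C@@H](c4cc(OCc5ccccc5)cc(OCc5ccccc5)c4)c23)[C@H]1c1cc(OCc2ccccc2)cc2O[C@H](c3ccc(OCc4ccccc4)cc3)[C@@H](c3cc(OCc4ccccc4)cc(OCc4ccccc4)c3)c12 | intermediate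
39 | (2S,3S,4S,5R)-2,5-bis(4-hydroxyphenyl)-3,4-bis[(2S,3S)-3-(3,5-dihydroxyphenyl)-6-hydroxy-2-(4-hydroxyphenyl)-2,3-dihydro-1-benzofuran-4-yl]oxolane | Oc1ccc(cc1)[C@H]1O[C@@H](c2ccc(O)cc2)[C@H](c2cc(O)cc3O[C@H](c4ccc(O)cc4)[C@@H](c4cc(O)cc(O)c4)c23)[C@H]1c1cc(O)cc2O[C@H](c3ccc(O)cc3)[C@@H](c3cc(O)cc(O)c3)c12 | target

**Step count and risks**

Total step count: 22. Longest linear sequence: 15 steps (steps 1, 2 and 10–22).

Steps most likely to fail:

1. Step 17 (α-arylation). The C–C reductive elimination at a carbon flanked by two ortho-substituted aryl groups may be slow. β-Hydride elimination of the palladium enolate to the butenolide, closure of the zinc enolate onto the ortho nitrile, or fluoride-induced loss of the aryl silyl ether may then take over. The fallback sets out from 28 and 14 and returns at 29, with the polarity of the bond formation reversed. The silyl ketene acetal 28 is brominated (NBS, THF, −78 °C) to the α-bromolactone F1. Bromide 14 is converted by magnesium insertion in the presence of LiCl and ZnCl2 into the arylzinc chloride F2. A nickel-catalysed Negishi arylation of the secondary α-bromo lactone (NiCl2·glyme, bipyridine ligand, THF–DMA, 0 °C → rt) joins the two through a C3 radical, and brief DBU treatment equilibrates C3 to the all-trans lactone 29.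

2. Step 20 (key step). The carbene may insert into the tertiary benzylic C–H bonds of the oxolane (C3–H, C5–H), or the diazo compound may form azine, or substrate and catalyst may be mismatched in facial selectivity. The fallback sets out from 32 and returns at 39; ring B is still closed last, but by a formal (4+1) annulation of an ortho-quinone methide. DIBAL-H (toluene, −78 °C) reduces the nitrile to the aldehyde F3. Addition of Grignard reagent 9 and trapping of the alkoxide with Ac2O gives the benzhydryl acetate F4 (both carbinol epimers). The sulfonium salt F5 is made from chloride 4 (Me2S, NaBF4, MeCN). Treatment of F4 with Bu4NF and Cs2CO3 in the presence of F5 removes the silyl group; the 4-hydroxybenzyl ether then fragments by 1,6-elimination to unmask the ring B phenoxide, and loss of acetate gives the ortho-quinone methide. The sulfur ylide adds and closes to the trans-dihydrobenzofuran F6 (all ten phenols benzylated). Hydrogenolysis as in step 22 gives 39. The configuration at C3 of ring B then rests on substrate control, and diastereomers would have to be separated.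

3. Step 21 (epimerisation). The quinone methide may tautomerise to the ring-opened stilbene phenol instead of reclosing, or the inversion may stay incomplete. The fallback sets out from 36 and returns at 39. Buffered desilylation (Bu4NF/AcOH, THF, 0 °C) gives the cis phenol 37 as an isolated compound. Hydrogenolysis (H2, Pd/C) gives the fully deprotected ring B C2-epimer F7. The inversion is then done last, on the free polyphenol, in degassed MeOH–aqueous NaHCO3 at 40 °C under argon. There both dihydrobenzofuran rings can open to quinone methides and reclose trans, while the oxolane, whose opening would need an alkoxide leaving group, should stay intact.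

Further compounds
F1 | step 17 | (4S,5R)-5-[4-(benzyloxy)phenyl]-3-bromo-4-(CA)oxolan-2-one (C3 epimers) | O=C1C(Br)[C@@H](c2cc(OCc3ccccc3)cc(OCc3ccc(O[Si](C(C)C)(C(C)C)C(C)C)cc3)c2C#N)[C@H](c2ccc(OCc3ccccc3)cc2)O1
F2 | step 17 | [(2S,3S)-6-(benzyloxy)-2-[4-(benzyloxy)phenyl]-3-[3,5-bis(benzyloxy)phenyl]-2,3-dihydro-1-benzofuran-4-yl]zinc chloride | Cl[Zn]c1cc(OCc2ccccc2)cc2O[C@H](c3ccc(OCc4ccccc4)cc3)[C@@H](c3cc(OCc4ccccc4)cc(OCc4ccccc4)c3)c12
F3 | step 20 | aldehyde corresponding to nitrile 32 (C≡N replaced by CH=O) | C(c1ccccc1)Oc1ccc(cc1)[C@H]1O[C@@H](c2ccc(OCc3ccccc3)cc2)[C@H](c2cc(OCc3ccccc3)cc(OCc3ccc(O[Si](C(C)C)(C(C)C)C(C)C)cc3)c2C=O)[C@H]1c1cc(OCc2ccccc2)cc2O[C@H](c3ccc(OCc4ccccc4)cc3)[C@@H](c3cc(OCc4ccccc4)cc(OCc4ccccc4)c3)c12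
F4 | step 20 | benzhydryl acetate from F3 and 9 (carbinol epimers) | C(c1ccccc1)Oc1ccc(cc1)[C@H]1O[C@@H](c2ccc(OCc3ccccc3)cc2)[C@H](c2cc(OCc3ccccc3)cc(OCc3ccc(O[Si](C(C)C)(C(C)C)C(C)C)cc3)c2C(OC(C)=O)c2cc(OCc3ccccc3)cc(OCc3ccccc3)c2)[C@H]1c1cc(OCc2ccccc2)cc2O[C@H](c3ccc(OCc4ccccc4)cc3)[C@@H](c3cc(OCc4ccccc4)cc(OCc4ccccc4)c3)c12
F5 | step 20 | [4-(benzyloxy)benzyl]dimethylsulfonium tetrafluoroborate | C[S+](C)Cc1ccc(OCc2ccccc2)cc1.F[B-](F)(F)F
F6 | step 20 | deca-O-benzyl ether of 39 | C(c1ccccc1)Oc1ccc(cc1)[C@H]1O[C@@H](c2ccc(OCc3ccccc3)cc2)[C@H](c2cc(OCc3ccccc3)cc3O[C@H](c4ccc(OCc5ccccc5)cc4)[C@@H](c4cc(OCc5ccccc5)cc(OCc5ccccc5)c4)c23)[C@H]1c1cc(OCc2ccccc2)cc2O[C@H](c3ccc(OCc4ccccc4)cc3)[C@@H](c3cc(OCc4ccccc4)cc(OCc4ccccc4)c3)c12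
F7 | step 21 | ring B C2-epimer of 39 (ring B 2R,3S, cis) | Oc1ccc(cc1)[C@H]1O[C@@H](c2ccc(O)cc2)[C@H](c2cc(O)cc3O[C@@H](c4ccc(O)cc4)[C@@H](c4cc(O)cc(O)c4)c23)[C@H]1c1cc(O)cc2O[C@H](c3ccc(O)cc3)[C@@H](c3cc(O)cc(O)c3)c12
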